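(The numbers in the tables are calculated with constants of no real substance; the scatter is artificial.)

The amber run still holds 24.1 % of its substrate at 5.00 d, with target at 8.9 %, so flasks of this recipe are read on a rising curve, where lost time costs target.

| flask | substrate | reagent | temperature | remark | time |
|---|---|---|---|---|---|
| amber | 0.050 M | 0.80 equiv | 20 °C | run made earlier |  |
| red | 0.050 M | 1.1 equiv | 31 °C | run made earlier |  |
| violet | 0.050 M | 1.8 equiv | 20 °C | run made earlier |  |
| grey | 0.075 M | 0.80 equiv | 31 °C | run made earlier |  |
| midnight | 0.050 M (fed, over 50 h) | 0.800 equiv | 25 °C | all else is in the flask from the start; the feed brings no volume worth counting | 5.0 d |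
| winter | 0.050 M (in portions, 5, over 50 h) | 0.800 equiv | 25 °C | first portion at the start, last at 50 h | 5.0 d |
| noon | 0.050 M | 0.800 equiv | 25 °C | everything together at the start | 5.0 d |
| spring | 0.050 M | 0.800 equiv (fed, over 50 h) |  | the addition at 5 °C, then warmed to 25 °C; the feed brings no volume worth counting | 5.0 d |

- amber (time / d: target / %, substrate / %): 1.04: 0.1, 54.9; 2.08: 2.2, 40.3; 3.00: 4.2, 33.7; 4.00: 5.6, 29.6; 5.00: 8.9, 24.1
- red (time / d: target / %, substrate / %): 0.833: 5.9, 33.8; 1.67: 16.9, 18.1; 2.50: 22.3, 10.3; 3.00: 24.0, 4.9; 4.00: 29.0, 1.4
- violet (time / d: target / %, substrate / %): 0.333: 0, 81.0; 1.04: 0.7, 55.6; 1.67: 2.6, 46.3; 3.00: 6.9, 35.2; 4.00: 11.9, 29.5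
- grey (time / d: target / %, substrate / %): 0.833: 7.2, 34.2; 1.67: 15.6, 16.4; 2.50: 19.2, 6.9; 3.00: 23.8, 5.5; 4.00: 24.5, 0.2

(each reading ± 1 percentage point)

1. the best flask by amount of target, in percent of the substrate charged; "all alike" if 1.5 percentage points covers them all (midnight / winter / noon / spring / all alike)
2. amount of target at the end, in percent of the substrate charged, midnight
3. amount of target at the end, in percent of the substrate charged, winter
4. amount of target at the end, in percent of the substrate charged, noon
5. amount of target at the end, in percent of the substrate charged, spring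

- a species is counted by the substrate in it: one side product counts as two
- reactions considered so far: substrate -> intermediate; reagent + intermediate -> target; substrate + intermediate -> side product; reagent + target -> over-reaction product; substrate <-> dormant form

Noon serves as the zero of the scale. A steady feed and evenly spaced portions are both symmetric about the middle of the addition, so substrate in midnight and in winter arrives on average 25.0 h late. These two flasks should therefore stand level, below noon by a factor set by the steepness of the climb.

That steepness, read between the second and last readings, is 1.59 in amber, which still shows its induction period, and 0.618 in red. Across this range the midnight factor moves from 0.689 to 0.866. It stays below one, so the order holds while the size shifts. The middle value serves for 25 °C: 1.11, the growth exponent, the per cent of target gained per per cent of time.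

Temperature acts as a clock. Substrate falls to about a third at 3.00 d in amber and at 0.833 d in red, a speed-up of 3.60. Amber is noon's recipe run colder, and its last reading enters both as the amount carried over and through the exponent, so raising that reading by 1 percentage point moves noon by 2.6 points.

clock gain, amber to noon = 1.79
noon = amber's target × gain^exponent = 16.9 %
midnight, winter = noon × (1 − delay/time)^exponent = 13.1 %
clock loss in the cold = 10.3
spring = 10.1 %

Noon leads midnight by 3.8 points, more than the margin.

The forecast gives 14.5 %, 15 %, 16 % and 7.5 % for midnight, winter, noon and spring, with noon best, holding that “Spring loses 50 h to the cold”; its spring stands below this reckoning's 10.1 %.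

The flasks give 13.8 %, 13.8 %, 17.2 % and 10.3 %, with noon ahead.

    substrate → intermediate (k = 5.60 × 10⁻⁶ s⁻¹, Ea = 99.0 kJ mol⁻¹)
    reagent + intermediate → target (k = 4.00 × 10⁻⁵ M⁻¹ s⁻¹, Ea = 81.0 kJ mol⁻¹)
    substrate + intermediate → side product (k = 3.40 × 10⁻⁵ M⁻¹ s⁻¹, Ea = 85.0 kJ mol⁻¹)
    reagent + target → over-reaction product (k = 3.80 × 10⁻⁵ M⁻¹ s⁻¹, Ea = 79.0 kJ mol⁻¹)
    substrate ⇌ dormant form (K = 0.470, k = 1.20 × 10⁻⁵ s⁻¹, Ea = 100 kJ mol⁻¹, ΔH = −34.0 kJ mol⁻¹)
    (constants at 25 °C)

Midnight over noon is 0.802, against the reckoned 0.772. The neighbour of noon charged at 0.013 M substrate, same equivalents, has no delay, so the delay factor is one, yet it gives 7.52 % target. Read through the exponent 1.11, that amount stands where noon's curve would be after 2.36 d.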